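**Retrosynthetic overview**
Rings: A = p-phenylene, B = 1,2,3-substituted ring (C1 bridge, O2 ether, O3–H), C = m-phenylene, D = 3,4,5-trioxygenated ring on the (S)-carbinol carbon. The only ring to build is the 18-membered macrocycle.
Key disconnection: O3(D)–C4(A) together with C1(A)–CH2. Ring A then leaves as 1-bromo-4-iodobenzene, which one operation (Heck at C–I, then Ullmann closure at C–Br) stitches between a vinyl group on ring B and a phenoxide of ring D.
Enabling feature: ring A carries only its two para bonds, so a 1,4-dihalobenzene with graded halogens can stand for it. Ring D is locally C2-symmetric about its C1–C4 axis, so O3 and O5 are interchangeable and only O4 needs a blocking group.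
The acyclic three-ring precursor comes from an Ivanov–Claisen/decarboxylation union (C–CH2–CO–D), an SNAr ether synthesis (B–O–C), and an asymmetric transfer hydrogenation that sets the stereocentre before ring closure.
Endgame: one hydrogenation saturates the A–B bridge and removes both benzyl groups.

Key step: step 8

Assumption: the carbinol carbon of the given SMILES is (S) by CIP analysis, and the macrocycles are taken to be conformationally mobile, so this carbon is the only stereogenic unit.

Step 1
Reactants: 1 2-fluoro-3-hydroxybenzaldehyde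
Product: 2 3-(benzyloxy)-2-fluorobenzaldehyde
Conditions: BnBr, K2CO3, DMF, rt
Reagents that add atoms: benzyl bromide, BrCc1ccccc1
Why: Williamson ether synthesis on the only phenol; the benzyl ether should survive the later base, Grignard, Pd and Cu steps and leaves in step 9.

Step 2
Reactants: 2 3-(benzyloxy)-2-fluorobenzaldehyde; 3 3-hydroxyphenylacetic acid
Product: 4 {3-[2-(benzyloxy)-6-formylphenoxy]phenyl}acetic acid
Conditions: K2CO3, DMSO, 120 °C; then 1 M HCl
Reagents that add atoms: none
Why: SNAr (addition–elimination): the ortho-formyl group stabilises the Meisenheimer adduct at C2, so the phenoxide of 3 displaces fluoride, while the carboxylate is too weak a nucleophile to compete and keeps the benzylic CH2 from condensing with the aldehyde.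

Step 3
Reactants: 4 {3-[2-(benzyloxy)-6-formylphenoxy]phenyl}acetic acid
Product: 5 {3-[2-(benzyloxy)-6-vinylphenoxy]phenyl}acetic acid
Conditions: Ph3PCH3Br, KOt-Bu, THF, 0 °C → rt; then 1 M HCl
Reagents that add atoms: methyltriphenylphosphonium bromide, C[P+](c1ccccc1)(c1ccccc1)c1ccccc1.[Br-]
Why: Wittig methylenation of the aryl aldehyde; one extra equivalent of base merely holds the acid as its inert carboxylate.

Step 4
Reactants: 6 methyl gallate
Product: 7 methyl 4-(benzyloxy)-3,5-dihydroxybenzoate
Conditions: BnBr (1 equiv), KHCO3, KI (cat.), DMF, rt → 40 °C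
Reagents that add atoms: benzyl bromide, BrCc1ccccc1
Why: Regioselective Williamson alkylation: the 4-OH, para to the ester and flanked by two hydrogen-bond donors, is the most acidic, so the weak base ionises and alkylates only this oxygen.

Step 5
Reactants: 7 methyl 4-(benzyloxy)-3,5-dihydroxybenzoate
Product: 8 methyl 4-(benzyloxy)-3,5-bis(tert-butyldimethylsilyloxy)benzoate
Conditions: TBSCl, imidazole, DMF, rt
Reagents that add atoms: tert-butyldimethylsilyl chloride, CC(C)(C)[Si](C)(C)Cl
Why: Standard imidazole-promoted silylation masks both acidic phenols for the organomagnesium step.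

Step 6
Reactants: 5 {3-[2-(benzyloxy)-6-vinylphenoxy]phenyl}acetic acid; 8 methyl 4-(benzyloxy)-3,5-bis(tert-butyldimethylsilyloxy)benzoate
Product: 10 1-[4-(benzyloxy)-3,5-bis(tert-butyldimethylsilyloxy)phenyl]-2-{3-[2-(benzyloxy)-6-vinylphenoxy]phenyl}ethan-1-one, via beta-keto acid 9 (not isolated)
Conditions: 5, t-BuMgCl (3.5 equiv), THF, 0 °C; then 8, 55 °C; then 1 M HCl, rt
Reagents that add atoms: none
Why: Ivanov-type Claisen condensation: the chloromagnesium enediolate of arylacetic acid 5 is C-acylated by ester 8, excess hindered base stores the product as its chelated dianion, and the β-keto acid 9 set free on acidification loses CO2 spontaneously, its transient stereocentre vanishing with it.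

Step 7
Reactants: 10 the ketone of step 6
Product: 11 (1S)-1-[4-(benzyloxy)-3,5-bis(tert-butyldimethylsilyloxy)phenyl]-2-{3-[2-(benzyloxy)-6-vinylphenoxy]phenyl}ethan-1-ol
Conditions: (S,S)-Ts-DENEB (1 mol%), HCO2H/Et3N (5:2), EtOAc, 40 °C
Reagents that add atoms: none
Why: Noyori–Ikariya asymmetric transfer hydrogenation: in the six-membered outer-sphere transition state ring D lies next to the η6-arene of the (S,S)-catalyst (CH/π attraction) and the benzyl residue points away, so hydride reaches the Re face and sets the (S)-carbinol, while vinyl, benzyl and silyl groups are inert.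

Step 8
Reactants: 11 the (S)-alcohol of step 7; 12 1-bromo-4-iodobenzene
Product: 15 (S,E)-configured di-O-benzyl macrocycle with a CH=CH bridge between rings A and B, via E-bromostilbene 13 (not isolated), via bis-phenol 14 (not isolated)
Conditions: (a) 12 (1.0 equiv), Pd(OAc)2 (3 mol%), n-Bu4NBr, Cs2CO3, DMF, 80 °C, 0.15 M; (b) syringe-pump addition of this solution to CuI, N,N-dimethylglycine, CsF, Cs2CO3, DMF/1,4-dioxane, 105 °C, Ar, final 2 mM
Reagents that add atoms: none
Why: Ligand-free Pd(0) inserts only into the weaker C–I bond of 12, and syn-carbopalladation of the ring-B vinyl group at its CH2 terminus followed by syn β-hydride elimination (Mizoroki–Heck reaction) gives the (E)-4-bromostilbene 13 with the C–Br bond intact. On slow addition to CsF/Cu(I), fluoride cleaves both O–Si bonds, a cesium phenoxide of 14 binds Cu(I), and intramolecular oxidative addition into the ring-A C–Br bond followed by C–O reductive elimination (Ullmann diaryl ether synthesis) forms the O3(D)–C4(A) bond. The one ring that closes is the 18-membered macrocycle: it forms end to end through a 19-membered cupracycle that contracts on reductive elimination under pseudo-high dilution, the closest known reaction type being Ullmann macrocyclisation of o-alkoxyphenols onto 4-alkyl- or 4-alkenylaryl halides to 14- to 18-membered diaryl ether cyclophanes. No stereocentre is created: the alkene geometry follows from the Heck mechanism and is erased in step 9, and the (S)-carbinol should not ionise or epimerise because O4 para to it is benzylated (no p-quinone methide) and carbonate does not form the alkoxide. The order C–C before C–O is fixed by I > Br in oxidative addition and by adding copper only after the Heck stage; O3 versus O5 needs no control because rotation about the C1(D)–carbinol bond interchanges them and both give the same ring, O4(D) and O3(B) are blocked as benzyl ethers, and the protonated secondary alcohol is a far poorer partner for Cu(I) than a phenoxide. The proton lost from the vinyl group reaches the remaining phenoxide through the carbonate buffer, so 15 should leave the flask with exactly the free O5–H that the target needs.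

Step 9
Reactants: 15 the macrocycle of step 8
Product: 16 target, (S)-configured CNP0333307.1
Conditions: H2 (1 atm), 10% Pd/C, EtOAc/THF, rt, stopped after uptake of three equivalents of H2
Reagents that add atoms: none
Why: Heterogeneous hydrogenation and hydrogenolysis: the stilbene C=C and the two aryl benzyl ethers react much faster on Pd than a secondary benzylic C–OH under neutral conditions, so the stereocentre should stay untouched.

**Compound list**
1 | 2-fluoro-3-hydroxybenzaldehyde | O=Cc1cccc(O)c1F | starting material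
2 | 3-(benzyloxy)-2-fluorobenzaldehyde | O=Cc1cccc(OCc2ccccc2)c1F | intermediate
3 | 3-hydroxyphenylacetic acid | OC(=O)Cc1cccc(O)c1 | starting material
4 | {3-[2-(benzyloxy)-6-formylphenoxy]phenyl}acetic acid | O=Cc1cccc(OCc2ccccc2)c1Oc1cccc(CC(=O)O)c1 | intermediate
5 | {3-[2-(benzyloxy)-6-vinylphenoxy]phenyl}acetic acid | C=Cc1cccc(OCc2ccccc2)c1Oc1cccc(CC(=O)O)c1 | intermediate
6 | methyl gallate (methyl 3,4,5-trihydroxybenzoate) | COC(=O)c1cc(O)c(O)c(O)c1 | starting material
7 | methyl 4-(benzyloxy)-3,5-dihydroxybenzoate | COC(=O)c1cc(O)c(OCc2ccccc2)c(O)c1 | intermediate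
8 | methyl 4-(benzyloxy)-3,5-bis(tert-butyldimethylsilyloxy)benzoate | COC(=O)c1cc(O[Si](C)(C)C(C)(C)C)c(OCc2ccccc2)c(O[Si](C)(C)C(C)(C)C)c1 | intermediate
9 | racemic 3-[4-(benzyloxy)-3,5-bis(TBSO)phenyl]-2-{3-[2-(benzyloxy)-6-vinylphenoxy]phenyl}-3-oxopropanoic acid | C=Cc1cccc(OCc2ccccc2)c1Oc1cccc(C(C(=O)O)C(=O)c2cc(O[Si](C)(C)C(C)(C)C)c(OCc3ccccc3)c(O[Si](C)(C)C(C)(C)C)c2)c1 | intermediate
10 | 1-[4-(benzyloxy)-3,5-bis(TBSO)phenyl]-2-{3-[2-(benzyloxy)-6-vinylphenoxy]phenyl}ethan-1-one | C=Cc1cccc(OCc2ccccc2)c1Oc1cccc(CC(=O)c2cc(O[Si](C)(C)C(C)(C)C)c(OCc3ccccc3)c(O[Si](C)(C)C(C)(C)C)c2)c1 | intermediate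
11 | (1S)-1-[4-(benzyloxy)-3,5-bis(TBSO)phenyl]-2-{3-[2-(benzyloxy)-6-vinylphenoxy]phenyl}ethan-1-ol | C=Cc1cccc(OCc2ccccc2)c1Oc1cccc(C[C@H](O)c2cc(O[Si](C)(C)C(C)(C)C)c(OCc3ccccc3)c(O[Si](C)(C)C(C)(C)C)c2)c1 | intermediate
12 | 1-bromo-4-iodobenzene | Brc1ccc(I)cc1 | starting material
13 | (1S)-1-[4-(benzyloxy)-3,5-bis(TBSO)phenyl]-2-(3-{2-(benzyloxy)-6-[(E)-2-(4-bromophenyl)vinyl]phenoxy}phenyl)ethan-1-ol | Brc1ccc(/C=C/c2cccc(OCc3ccccc3)c2Oc2cccc(C[C@H](O)c3cc(O[Si](C)(C)C(C)(C)C)c(OCc4ccccc4)c(O[Si](C)(C)C(C)(C)C)c3)c2)cc1 | intermediate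
14 | 3,5-bis-phenol of 13 (both TBS groups removed; present as cesium phenoxide) | Brc1ccc(/C=C/c2cccc(OCc3ccccc3)c2Oc2cccc(C[C@H](O)c3cc(O)c(OCc4ccccc4)c(O)c3)c2)cc1 | intermediate
15 | 18-membered macrocycle: O3(D) bound to C4(A), O4(D) and O3(B) benzylated, O5(D)–H free, (E)-CH=CH between A and B, (S)-carbinol | Oc1cc2cc(c1OCc3ccccc3)Oc4ccc(cc4)/C=C/c5cccc(OCc6ccccc6)c5Oc7cccc(c7)C[C@@H]2O | intermediate
16 | CNP0333307.1, (S)-carbinol | Oc1cc2cc(c1O)Oc1ccc(cc1)CCc1cccc(O)c1Oc1cccc(c1)C[C@@H]2O | target

Total step count: 9. Longest linear sequence: 7 steps (1, 2, 3, 6, 7, 8, 9).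

**Steps most likely to fail**

Step 8. Ring closure may lose against oligomerisation, because the rigid (E)-alkene rod holds the phenoxide and the C–Br bond apart. Phenoxides may also be capped by left-over 12. The fallback uncouples the two events and makes the rod flexible before closure. It sets out from 13, isolated after stage (a). Diimide (TsNHNH2, NaOAc, aq. DME, reflux) saturates the alkene without touching C–Br or O–Bn and gives the bibenzyl bromide F1. TBAF/AcOH gives the bis-phenol F2. A separate high-dilution Ullmann closure of this flexible seco-bromide (CuI, N,N-dimethylglycine, Cs2CO3, dioxane, 100 °C) forms the same O3(D)–C4(A) bond and gives the saturated di-O-benzyl macrocycle F3. Hydrogenolysis as in step 9 brings the route back at 16.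

Step 9. Once O4 is free, the p-hydroxybenzylic C–OH may be hydrogenolysed, or may racemise through a p-quinone methide on the catalyst surface. The fallback sets the stereocentre last and sets out from ketone 10. The stitching of step 8 is run on 10 with 12. The bromostilbene ketone F4 and its bis-phenol F5 form in the flask and close to the macrocyclic ketone F6. Hydrogenation and hydrogenolysis at the ketone stage, where no benzylic C–OH is at risk and the electron-rich aryl ketone reduces slowly, give the triphenolic saturated ketone F7. Asymmetric transfer hydrogenation with a tethered (S,S)-Ru–TsDPEN catalyst in aqueous sodium formate then sets the (S)-carbinol and returns to the route at 16.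

Step 6. Acylation of the enediolate by the electron-rich ester may be too slow, so that proton transfer or attack at silicon takes over. The fallback replaces the acylation by an aldol addition and an oxidation, and sets out from 8 and 5. DIBAL-H reduces 8 to the benzylic alcohol F8. MnO2 gives the aldehyde F9. The Ivanov reaction of the enediolate of 5 with this far more electrophilic partner gives the β-hydroxy acid F10 as a diastereomer mixture. Dess–Martin oxidation gives β-keto acid 9, which decarboxylates and returns to the route at 10.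

**Further compounds**
F1 | step 8 | (1S)-1-[4-(benzyloxy)-3,5-bis(TBSO)phenyl]-2-(3-{2-(benzyloxy)-6-[2-(4-bromophenyl)ethyl]phenoxy}phenyl)ethan-1-ol | Brc1ccc(CCc2cccc(OCc3ccccc3)c2Oc2cccc(C[C@H](O)c3cc(O[Si](C)(C)C(C)(C)C)c(OCc4ccccc4)c(O[Si](C)(C)C(C)(C)C)c3)c2)cc1
F2 | step 8 | 3,5-bis-phenol of F1 | Brc1ccc(CCc2cccc(OCc3ccccc3)c2Oc2cccc(C[C@H](O)c3cc(O)c(OCc4ccccc4)c(O)c3)c2)cc1
F3 | step 8 | saturated (S)-di-O-benzyl macrocycle (O4(D) and O3(B) benzylated) | Oc1cc2cc(c1OCc3ccccc3)Oc4ccc(cc4)CCc5cccc(OCc6ccccc6)c5Oc7cccc(c7)C[C@@H]2O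
F4 | step 9 | 1-[4-(benzyloxy)-3,5-bis(TBSO)phenyl]-2-(3-{2-(benzyloxy)-6-[(E)-2-(4-bromophenyl)vinyl]phenoxy}phenyl)ethan-1-one | Brc1ccc(/C=C/c2cccc(OCc3ccccc3)c2Oc2cccc(CC(=O)c3cc(O[Si](C)(C)C(C)(C)C)c(OCc4ccccc4)c(O[Si](C)(C)C(C)(C)C)c3)c2)cc1
F5 | step 9 | 3,5-bis-phenol of F4 | Brc1ccc(/C=C/c2cccc(OCc3ccccc3)c2Oc2cccc(CC(=O)c3cc(O)c(OCc4ccccc4)c(O)c3)c2)cc1
F6 | step 9 | (E)-di-O-benzyl macrocyclic ketone | Oc1cc2cc(c1OCc3ccccc3)Oc4ccc(cc4)/C=C/c5cccc(OCc6ccccc6)c5Oc7cccc(c7)CC2=O
F7 | step 9 | saturated triphenolic macrocyclic ketone | Oc1cc2cc(c1O)Oc3ccc(cc3)CCc4cccc(O)c4Oc5cccc(c5)CC2=O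
F8 | step 6 | [4-(benzyloxy)-3,5-bis(TBSO)phenyl]methanol | OCc1cc(O[Si](C)(C)C(C)(C)C)c(OCc2ccccc2)c(O[Si](C)(C)C(C)(C)C)c1
F9 | step 6 | 4-(benzyloxy)-3,5-bis(TBSO)benzaldehyde | O=Cc1cc(O[Si](C)(C)C(C)(C)C)c(OCc2ccccc2)c(O[Si](C)(C)C(C)(C)C)c1
F10 | step 6 | 3-[4-(benzyloxy)-3,5-bis(TBSO)phenyl]-2-{3-[2-(benzyloxy)-6-vinylphenoxy]phenyl}-3-hydroxypropanoic acid (diastereomer mixture) | C=Cc1cccc(OCc2ccccc2)c1Oc1cccc(C(C(=O)O)C(O)c2cc(O[Si](C)(C)C(C)(C)C)c(OCc3ccccc3)c(O[Si](C)(C)C(C)(C)C)c2)c1
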